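The oxane is numbered O1, C2 (arylethyl-bearing) to C6 (syringyl-bearing), and the ring is cut at C3–C4 and O1–C2. The C2–C3–C4(OH) segment is an aldol retron: C2 and C3 are the carbonyl and methyl carbons of zingerone, while O1, C6, C5 and C4 come from an (S)-β-silyloxy aldehyde. In one flask the silyl enol ether of zingerone adds to this aldehyde (1,3-anti aldol, sets C4) and the δ-silyloxy ketone formed is closed by reductive etherification (axial hydride, sets C2). The step exploits the anti relation between O1 on C6 and the C4 hydroxyl and the all-equatorial 2,4,6-pattern of the ring. Both precursors are acyclic.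

Key step: step 6

Remark: the B-allyl reagent of the (+)-α-pinene series, made from (−)-Ipc2BOMe, is taken to deliver allyl to the Si face of aryl aldehydes, which gives the (S)-carbinol.

Step 1
Reactants: 1 syringaldehyde (4-hydroxy-3,5-dimethoxybenzaldehyde)
Product: 2 4-formyl-2,6-dimethoxyphenyl 4-methylbenzenesulfonate
Conditions: TsCl, Et3N, DMAP (cat.), CH2Cl2, 0 °C to rt
Reagents that add atoms: p-toluenesulfonyl chloride, Cc1ccc(S(=O)(=O)Cl)cc1
Why: O-sulfonylation of the phenol (substitution at sulfur); the tosylate withstands base and Lewis acid and makes the aryl ring electron-poor enough to keep the later benzylic C–O bond from ionising.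

Step 2
Reactants: 2 4-formyl-2,6-dimethoxyphenyl 4-methylbenzenesulfonate
Product: 4 4-[(1S)-1-hydroxybut-3-en-1-yl]-2,6-dimethoxyphenyl 4-methylbenzenesulfonate, via O-diisopinocampheylborinic ester 3 (not isolated)
Conditions: (−)-Ipc2BOMe, CH2=CHCH2MgBr, Et2O, 0 °C to rt; then 2, −78 °C; then NaOH, H2O2, 0 °C to rt
Reagents that add atoms: allylmagnesium bromide, C=CC[Mg]Br (its allyl group is passed on by B-allyldiisopinocampheylborane, C=CCB([C@@H]1C[C@@H]2C[C@H]([C@H]1C)C2(C)C)[C@@H]1C[C@@H]2C[C@H]([C@H]1C)C2(C)C)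
Why: Brown asymmetric allylboration, in which the isopinocampheyl ligands of the (+)-α-pinene series steer allyl through a closed chair transition state to the Si face of the aldehyde and so set the (S)-carbinol centre (the future C6); oxidative work-up of borinic ester 3 frees the alcohol and leaves the aryl tosylate intact.

Step 3
Reactants: 4 4-[(1S)-1-hydroxybut-3-en-1-yl]-2,6-dimethoxyphenyl 4-methylbenzenesulfonate
Product: 5 2,6-dimethoxy-4-[(1S)-1-(triethylsilyloxy)but-3-en-1-yl]phenyl 4-methylbenzenesulfonate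
Conditions: TESCl, imidazole, DMF, 0 °C to rt
Reagents that add atoms: chlorotriethylsilane, CC[Si](CC)(CC)Cl
Why: imidazole-mediated silylation of the secondary alcohol; the triethylsilyl ether masks the oxygen through the ozonolysis and later serves as the oxygen nucleophile of the ring closure, and the stereocentre is not touched.

Step 4
Reactants: 5 2,6-dimethoxy-4-[(1S)-1-(triethylsilyloxy)but-3-en-1-yl]phenyl 4-methylbenzenesulfonate
Product: 7 2,6-dimethoxy-4-[(1S)-3-oxo-1-(triethylsilyloxy)propyl]phenyl 4-methylbenzenesulfonate, via secondary ozonide 6 (not isolated)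
Conditions: O3, CH2Cl2, −78 °C (Sudan red 7B as end-point indicator); then PPh3, −78 °C to rt
Reagents that add atoms: ozone, [O-][O+]=O
Why: ozonolysis of the terminal alkene with reductive phosphine work-up of ozonide 6 should give the β-silyloxy aldehyde; the electron-poor arene and the silyl ether survive at −78 °C and the aldehyde is used at once to avoid β-elimination.

Step 5
Reactants: 8 zingerone (4-(4-hydroxy-3-methoxyphenyl)butan-2-one)
Product: 9 trimethyl{2-methoxy-4-[3-(trimethylsilyloxy)but-3-en-1-yl]phenoxy}silane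
Conditions: LiN(iPr)2 (2.2 equiv), TMSCl (2.5 equiv), THF, −78 °C (internal quench), then 0 °C; pentane, cold aq NaHCO3; used crude
Reagents that add atoms: chlorotrimethylsilane, C[Si](C)(C)Cl
Why: kinetic enolate formation with O-silylation, in which the first equivalent of amide base gives the phenoxide and the second removes a proton from the less hindered methyl group at −78 °C, so that trapping of both oxyanions should give the terminal silyl enol ether.

Step 6
Reactants: 7 2,6-dimethoxy-4-[(1S)-3-oxo-1-(triethylsilyloxy)propyl]phenyl 4-methylbenzenesulfonate; 9 trimethyl{2-methoxy-4-[3-(trimethylsilyloxy)but-3-en-1-yl]phenoxy}silane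
Product: 13 4-[(2S,4R,6S)-4-hydroxy-6-[2-(4-hydroxy-3-methoxyphenyl)ethyl]oxan-2-yl]-2,6-dimethoxyphenyl 4-methylbenzenesulfonate, via difluoroboron aldolate 10 (not isolated), via cyclic oxocarbenium ion 11 (not isolated), via O-boryl O-silyl oxane 12 (not isolated)
Conditions: BF3·OEt2 (1.2 equiv), CH2Cl2, −78 °C; then Et3SiH (5 equiv), TMSOTf (0.3 equiv), −78 to −20 °C; then K2CO3, MeOH, 0 °C
Reagents that add atoms: none
Why: BF3 activates aldehyde 7 and the methylene terminus of enol silane 9 adds to it (Mukaiyama aldol, C3–C4 bond) to give the boron-chelated aldolate 10; TMSOTf then lets the oxygen of the C6 triethylsilyl ether add to the chelate-activated ketone, the silyl group is lost, the silyl ketal ionises to oxocarbenium ion 11 (O1–C2 bond) and Et3SiH reduces it to 12, which the methanolic quench unmasks to 13. The closest known reaction types are the Lewis-acid-mediated Mukaiyama aldol of β-silyloxy aldehydes and the reductive etherification of δ-silyloxy ketones (silane reduction of a cyclic oxocarbenium ion), run here in one flask. The ring closes in the 6-exo-trig mode, the ether oxygen adding to the carbonyl carbon whose C=O bond lies outside the forming ring. C4 is controlled by the C6 stereocentre, since in the dipole-minimised open transition state of the aldehyde–BF3 complex the nucleophile enters anti to the β-silyloxy group (1,3-anti induction); C2 is controlled by the ring, since hydride adds axially to the half-chair of 11 that keeps the C6 aryl group and the C4 oxygen pseudoequatorial, which should give the 2,6-cis, all-equatorial oxane. The step needs attack through the terminal carbon of 9 (secured by the kinetic enol silane), an intact benzylic C6–O bond (secured by the electron-poor tosyloxy-substituted ring, which disfavours a benzylic cation) and no β-elimination of the C4 oxygen (secured by low temperature and excess silane).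

Step 7
Reactants: 13 4-[(2S,4R,6S)-4-hydroxy-6-[2-(4-hydroxy-3-methoxyphenyl)ethyl]oxan-2-yl]-2,6-dimethoxyphenyl 4-methylbenzenesulfonate
Product: 14 (2S,4R,6S)-2-(4-hydroxy-3,5-dimethoxyphenyl)-6-[2-(4-hydroxy-3-methoxyphenyl)ethyl]oxan-4-ol
Conditions: KOH, MeOH/H2O, reflux, under argon; then aq NH4Cl
Reagents that add atoms: none
Why: alkaline hydrolysis of the aryl sulfonate (hydroxide attacks sulfur and the phenoxide leaves); the oxane, the secondary alcohol and the three stereocentres are inert to base, and exclusion of air protects the electron-rich phenolates.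

Compound list

1 | syringaldehyde (4-hydroxy-3,5-dimethoxybenzaldehyde) | COc1cc(C=O)cc(OC)c1O | starting material
2 | 4-formyl-2,6-dimethoxyphenyl 4-methylbenzenesulfonate | COc1cc(C=O)cc(OC)c1OS(=O)(=O)c1ccc(C)cc1 | intermediate
3 | O-diisopinocampheylborinic ester of 4 (isopinocampheyl groups of the (+)-α-pinene series) | C=CC[C@@H](c1cc(OC)c(OS(=O)(=O)c2ccc(C)cc2)c(OC)c1)OB([C@@H]1C[C@@H]2C[C@H]([C@H]1C)C2(C)C)[C@@H]1C[C@@H]2C[C@H]([C@H]1C)C2(C)C | intermediate (not isolated)
4 | 4-[(1S)-1-hydroxybut-3-en-1-yl]-2,6-dimethoxyphenyl 4-methylbenzenesulfonate | C=CC[C@@H](c1cc(OC)c(OS(=O)(=O)c2ccc(C)cc2)c(OC)c1)O | intermediate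
5 | 2,6-dimethoxy-4-[(1S)-1-(triethylsilyloxy)but-3-en-1-yl]phenyl 4-methylbenzenesulfonate | C=CC[C@@H](c1cc(OC)c(OS(=O)(=O)c2ccc(C)cc2)c(OC)c1)O[Si](CC)(CC)CC | intermediate
6 | 2,6-dimethoxy-4-[(1S)-1-(triethylsilyloxy)-2-(1,2,4-trioxolan-3-yl)ethyl]phenyl 4-methylbenzenesulfonate (secondary ozonide, mixture at the trioxolane carbon) | C1(C[C@@H](c2cc(OC)c(OS(=O)(=O)c3ccc(C)cc3)c(OC)c2)O[Si](CC)(CC)CC)OCOO1 | intermediate (not isolated)
7 | 2,6-dimethoxy-4-[(1S)-3-oxo-1-(triethylsilyloxy)propyl]phenyl 4-methylbenzenesulfonate | O=CC[C@@H](c1cc(OC)c(OS(=O)(=O)c2ccc(C)cc2)c(OC)c1)O[Si](CC)(CC)CC | intermediate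
8 | zingerone (4-(4-hydroxy-3-methoxyphenyl)butan-2-one) | CC(=O)CCc1ccc(O)c(OC)c1 | starting material
9 | trimethyl{2-methoxy-4-[3-(trimethylsilyloxy)but-3-en-1-yl]phenoxy}silane | C=C(CCc1ccc(O[Si](C)(C)C)c(OC)c1)O[Si](C)(C)C | intermediate
10 | 4-[(1S,3S)-3-(difluoroboranyloxy)-7-[3-methoxy-4-(trimethylsilyloxy)phenyl]-5-oxo-1-(triethylsilyloxy)heptyl]-2,6-dimethoxyphenyl 4-methylbenzenesulfonate (difluoroboron aldolate) | COc1cc(CCC(=O)C[C@@H](OB(F)F)C[C@@H](c2cc(OC)c(OS(=O)(=O)c3ccc(C)cc3)c(OC)c2)O[Si](CC)(CC)CC)ccc1O[Si](C)(C)C | intermediate (not isolated)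
11 | cyclic oxocarbenium ion (cation): O1=C2 carries the 2-[3-methoxy-4-(trimethylsilyloxy)phenyl]ethyl chain, C4 the difluoroboranyloxy group and C6 the 3,5-dimethoxy-4-(tosyloxy)phenyl ring, C4 and C6 configured as in 10 | COc1cc(CCC2=[O+][C@H](c3cc(OC)c(OS(=O)(=O)c4ccc(C)cc4)c(OC)c3)C[C@H](OB(F)F)C2)ccc1O[Si](C)(C)C | intermediate (not isolated)
12 | 4-[(2S,4R,6S)-4-(difluoroboranyloxy)-6-{2-[3-methoxy-4-(trimethylsilyloxy)phenyl]ethyl}oxan-2-yl]-2,6-dimethoxyphenyl 4-methylbenzenesulfonate | COc1cc(CC[C@H]2C[C@@H](OB(F)F)C[C@@H](c3cc(OC)c(OS(=O)(=O)c4ccc(C)cc4)c(OC)c3)O2)ccc1O[Si](C)(C)C | intermediate (not isolated)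
13 | 4-[(2S,4R,6S)-4-hydroxy-6-[2-(4-hydroxy-3-methoxyphenyl)ethyl]oxan-2-yl]-2,6-dimethoxyphenyl 4-methylbenzenesulfonate | COc1cc(CC[C@H]2C[C@@H](O)C[C@@H](c3cc(OC)c(OS(=O)(=O)c4ccc(C)cc4)c(OC)c3)O2)ccc1O | intermediate
14 | (2S,4R,6S)-2-(4-hydroxy-3,5-dimethoxyphenyl)-6-[2-(4-hydroxy-3-methoxyphenyl)ethyl]oxan-4-ol (CNP0302691.1) | COc1cc(CC[C@H]2C[C@@H](O)C[C@@H](c3cc(OC)c(O)c(OC)c3)O2)ccc1O | target

Total step count: 7. Longest linear sequence: 6 steps (steps 1, 2, 3, 4, 6 and 7); step 5 prepares the second fragment.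

Steps most likely to fail

1. Step 6. What may go wrong: erosion of the 1,3-anti facial selectivity in the aldol stage, β-elimination of the boron aldolate, or direct silane reduction of the ketone before the silyl ether has closed the ring. The fallback leaves the aldol disconnection and builds the ring by a Prins cyclization. It sets out from 4. The partner aldehyde 3-(4-hydroxy-3-methoxyphenyl)propanal F1 is made by iBu2AlH reduction (CH2Cl2, −78 °C) of commercial methyl 3-(4-hydroxy-3-methoxyphenyl)propanoate. Alcohol 4 and F1 in CF3CO2H/CH2Cl2 (0 °C to rt) should condense to an oxocarbenium ion that cyclises through a chair with all substituents equatorial and is captured by trifluoroacetate, giving the all-cis (2S,4R,6S)-oxan-4-yl trifluoroacetate F2. K2CO3 in MeOH at rt then cleaves the ester, and the route is rejoined at 13. The electron-poor aryl ring of 4 guards against loss of configuration by oxonia-Cope rearrangement or benzylic ionisation.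

2. Step 5. What may go wrong: leakage of the enolisation to the internal methylene within the aggregated phenoxide–enolate, and hydrolytic loss of the labile trimethylsilyl groups during isolation. The fallback replaces the transient silyl protection by a robust one. It sets out from 8. TBSCl and imidazole in DMF should give the purifiable aryl silyl ether 4-[4-(tert-butyldimethylsilyloxy)-3-methoxyphenyl]butan-2-one F3. LiN(iPr)2 with TMSCl (THF, −78 °C) then enolises a neutral monoketone to the terminal silyl enol ether tert-butyl{2-methoxy-4-[3-(trimethylsilyloxy)but-3-en-1-yl]phenoxy}dimethylsilane F4. F4 and 7 under the conditions of step 6 should pass through the difluoroboron aldolate F5, the cyclic oxocarbenium ion F6 and the O-boryl oxane F7 (none isolated). A longer K2CO3/MeOH quench at rt, which also cleaves the aryl silyl ether but not the aryl tosylate, rejoins the route at 13.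

3. Step 2. What may go wrong: incomplete enantiofacial discrimination in the allyl transfer (temperature rise, magnesium salts), which would lower the optical purity of every later compound. The fallback replaces asymmetric synthesis by resolution. It sets out from 2. Barbier allylation (Zn, CH2=CHCH2Br, THF/aq NH4Cl, rt) should give racemic 4-(1-hydroxybut-3-en-1-yl)-2,6-dimethoxyphenyl 4-methylbenzenesulfonate F8. Lipase from Burkholderia cepacia with vinyl acetate in tert-butyl methyl ether (30 °C) should acylate the (R)-enantiomer to 4-[(1R)-1-acetoxybut-3-en-1-yl]-2,6-dimethoxyphenyl 4-methylbenzenesulfonate F9, which is removed by chromatography. The unreacted (S)-alcohol is 4, where the route is rejoined.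

Further compounds

F1 | step 6 | 3-(4-hydroxy-3-methoxyphenyl)propanal | COc1cc(CCC=O)ccc1O
F2 | step 6 | (2S,4R,6S)-2-[3,5-dimethoxy-4-(4-methylbenzenesulfonyloxy)phenyl]-6-[2-(4-hydroxy-3-methoxyphenyl)ethyl]oxan-4-yl trifluoroacetate | COc1cc(CC[C@H]2C[C@@H](OC(=O)C(F)(F)F)C[C@@H](c3cc(OC)c(OS(=O)(=O)c4ccc(C)cc4)c(OC)c3)O2)ccc1O
F3 | step 5 | 4-[4-(tert-butyldimethylsilyloxy)-3-methoxyphenyl]butan-2-one | CC(=O)CCc1ccc(O[Si](C)(C)C(C)(C)C)c(OC)c1
F4 | step 5 | tert-butyl{2-methoxy-4-[3-(trimethylsilyloxy)but-3-en-1-yl]phenoxy}dimethylsilane | C=C(CCc1ccc(O[Si](C)(C)C(C)(C)C)c(OC)c1)O[Si](C)(C)C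
F5 | step 5 | 4-[(1S,3S)-7-[4-(tert-butyldimethylsilyloxy)-3-methoxyphenyl]-3-(difluoroboranyloxy)-5-oxo-1-(triethylsilyloxy)heptyl]-2,6-dimethoxyphenyl 4-methylbenzenesulfonate | COc1cc(CCC(=O)C[C@@H](OB(F)F)C[C@@H](c2cc(OC)c(OS(=O)(=O)c3ccc(C)cc3)c(OC)c2)O[Si](CC)(CC)CC)ccc1O[Si](C)(C)C(C)(C)C
F6 | step 5 | cyclic oxocarbenium ion (cation), the aryl tert-butyldimethylsilyl ether analogue of 11 | COc1cc(CCC2=[O+][C@H](c3cc(OC)c(OS(=O)(=O)c4ccc(C)cc4)c(OC)c3)C[C@H](OB(F)F)C2)ccc1O[Si](C)(C)C(C)(C)C
F7 | step 5 | 4-[(2S,4R,6S)-6-{2-[4-(tert-butyldimethylsilyloxy)-3-methoxyphenyl]ethyl}-4-(difluoroboranyloxy)oxan-2-yl]-2,6-dimethoxyphenyl 4-methylbenzenesulfonate | COc1cc(CC[C@H]2C[C@@H](OB(F)F)C[C@@H](c3cc(OC)c(OS(=O)(=O)c4ccc(C)cc4)c(OC)c3)O2)ccc1O[Si](C)(C)C(C)(C)C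
F8 | step 2 | racemic 4-(1-hydroxybut-3-en-1-yl)-2,6-dimethoxyphenyl 4-methylbenzenesulfonate | C=CCC(O)c1cc(OC)c(OS(=O)(=O)c2ccc(C)cc2)c(OC)c1
F9 | step 2 | 4-[(1R)-1-acetoxybut-3-en-1-yl]-2,6-dimethoxyphenyl 4-methylbenzenesulfonate | C=CC[C@H](c1cc(OC)c(OS(=O)(=O)c2ccc(C)cc2)c(OC)c1)OC(C)=O
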